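**Direct plan and its weak points**

A direct plan would keep a purchased arene. 3,4,5-Trimethoxytoluene A1 would be formylated, demethylated ortho to CHO, benzylated, Dakin-oxidised and oxidised to the benzyloxyquinone A2.
A2 would be reduced to the hydroquinone A3, alkylated with all-E-hexaprenol A4 (BF3), re-oxidised to the benzyl ether A5 and debenzylated with BCl3.
Weakest would be the BF3 Friedel–Crafts allylation of A3 with A4. A free polyprenyl cation would invite Δ2′ E/Z erosion, attack through the tertiary terminus, chromanol closure and polyene cyclisation.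
That step would also spend the costly C30 piece in the least selective operation of the plan.
Weak would be the run-up from A1 to A3. It consists only of protecting-group and redox moves (a formyl carbon added to be excised, a quinone made, reduced and remade) and builds no skeletal bond.
Weak would be the closing BCl3 debenzylation of A5. Six acid-sensitive alkenes and two chelatable vinylogous esters (OBn, OMe) would meet a strong Lewis acid in the last step.

**Retrosynthetic overview of the new route**

1. The cut goes through the quinone ring, not the ring–chain bond. C1(=O)–C2(OH)–C3(OMe)–C4(=O) is read as a ring-opened squarate, and C6(CH3)=C5(hexaprenyl) as one alkenyl anion that already carries the chain.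
2. C1–C6 comes from 1,2-addition of that alkenyllithium to dimethyl squarate. C4–C5 and the only ring come from the key step, in which the squarate C–C bond absent from the target breaks (4π) and the dienylketene closes (6π).
3. OH versus OMe is settled inside the four-membered ring. The methoxy group β to the ketone is a vinylogous ester and the α one an enol ether, and cleaving the former gives a mirror-symmetric enolate, so OMe must end para to the methyl carbon.
4. The chain is joined early as an sp3–sp coupling (hexaprenyl bromide plus propynyl Grignard), followed by hydrozirconation–iodination. The six-membered ring forms in the penultimate step, and only unmasking and oxidation follow.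
5. By design there is no Friedel–Crafts step or allyl cation and no arene run-up, since the squarate brings all four oxygens at the right oxidation level. The endgame is buffered fluoride plus a mild oxidant instead of BCl3.

Key step: step 5

**Assumptions and conventions**
- The target has no stereocentre. Its stereochemistry is the five E-trisubstituted alkenes, which are bought with all-E-hexaprenol (taken as purchasable from isoprenoid suppliers) and never touched.
- The cyclobutenones are racemic at one carbon, which is erased on ring expansion.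
- Quinone numbering follows 2-hydroxy-3-methoxy-6-methyl-5-hexaprenyl-1,4-benzoquinone.
- In the cyclobutenones C1 is the ketone and C4 the oxygenated sp3 carbon. Cα (bearing CH3) and Cβ (bearing H and the chain) are the alkenyl carbons.
- Four-ring C4/C3/C2/C1 become quinone C1/C2/C3/C4. Cα/Cβ become C6/C5.

**Route**

Step 1
Reactants: 1 all-E-hexaprenol
Product: 2 all-E-hexaprenyl bromide
Conditions: PBr3 (0.4 equiv), Et2O, −10 → 0 °C, dark; used crude
Reagents that add atoms: phosphorus tribromide, BrP(Br)Br
Why: Bromination of a primary allylic alcohol through its phosphite ester (SN2 displacement, as practised for farnesyl and solanesyl bromide) should proceed at low temperature without allylic transposition or loss of the Δ2 E geometry, and no stereocentre is involved.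

Step 2
Reactants: 2 all-E-hexaprenyl bromide; 3 1-propynylmagnesium bromide
Product: 4 (5E,9E,13E,17E,21E)-6,10,14,18,22,26-hexamethylheptacosa-5,9,13,17,21,25-hexaen-2-yne
Conditions: 3 (1.3 equiv, THF solution), CuI (10 mol %), THF, −20 °C → rt
Reagents that add atoms: none
Why: Copper(I)-catalysed coupling of an alkynyl Grignard reagent with an allylic halide should deliver the propynyl group at the primary terminus (the γ-carbon is fully substituted), which makes the future ring–chain bond C5–C1′ as a plain sp3–sp substitution without an allyl cation, so that the E geometry is kept in the skipped enyne.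

Step 3
Reactants: 4 skipped enyne
Product: 6 (2E,5E,9E,13E,17E,21E)-2-iodo-6,10,14,18,22,26-hexamethylheptacosa-2,5,9,13,17,21,25-heptaene, via alkenylzirconocene chloride 5 (not isolated)
Conditions: Cp2Zr(H)Cl (1.8 equiv), THF, rt → 45 °C, dark; then I2 (to the colour end point), THF, −78 °C; aq. Na2S2O3/NaHCO3
Reagents that add atoms: iodine, II
Why: Hydrozirconation with the Schwartz reagent is a syn addition that, with excess reagent and gentle warming, equilibrates to the isomer with zirconium on the less hindered, methyl-bearing alkyne carbon, the trisubstituted alkenes being inert, and iodinolysis of the C–Zr bond with retention should give the E-iodide with iodine cis to the vinylic H.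

Step 4
Reactants: 6 E-alkenyl iodide; 7 dimethyl squarate
Product: 10 (±)-4-(tert-butyldimethylsilyloxy)-2,3-dimethoxy-4-[(2E,5E,9E,13E,17E,21E)-6,10,14,18,22,26-hexamethylheptacosa-2,5,9,13,17,21,25-heptaen-2-yl]cyclobut-2-en-1-one, via alkenyllithium 8 (not isolated), via lithium alkoxide 9 (not isolated)
Conditions: t-BuLi (2.0 equiv), Et2O, −78 °C; cannulated into 7 (1.1 equiv), THF, −78 °C; TBSOTf (1.2 equiv), −78 → 0 °C; aq. NaHCO3
Reagents that add atoms: tert-butyldimethylsilyl triflate, CC(C)(C)[Si](C)(C)OS(=O)(=O)C(F)(F)F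
Why: Iodine–lithium exchange with retention, 1,2-addition of the alkenyllithium to one of the two equivalent carbonyl groups of the squarate ester (the standard entry into 4-oxygenated cyclobutenones) and O-silylation of the alkoxide should give 10, the low temperature suppressing proton transfer from the doubly allylic CH2; the new C4 stereocentre is racemic and is erased in step 5.

Step 5
Reactants: 10 dimethoxy(silyloxy)cyclobutenone
Product: 15 3,4-bis(tert-butyldimethylsilyloxy)-2-methoxy-5-methyl-6-[(all-E)-hexaprenyl]phenol, via potassium enolate 11 (not isolated), via bis(silyl ether) 12 (not isolated), via dienylketene 13 (not isolated), via cyclohexadienone 14 (not isolated)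
Conditions: TMSOK (1.05 equiv), THF, 0 °C → rt; TBSCl (1.1 equiv), rt; diluted with toluene (ca. 0.01 M), THF distilled off, 110 °C, Ar
Reagents that add atoms: potassium trimethylsilanolate, C[Si](C)(C)[O-].[K+] (supplies the C3 oxygen); tert-butyldimethylsilyl chloride, CC(C)(C)[Si](C)(C)Cl
Why: Only the C3 methoxy group of 10 is a vinylogous methyl ester (β-carbon of the enone; the C2 methoxy group is a plain enol ether), so the silanolate should exchange it alone by conjugate addition–elimination, the reaction type by which 3-alkoxycyclobutenones and squarate esters are saponified, and the mirror-symmetric 1,3-dione enolate 11 gives the same (±)-12 whichever of its two enantiotopic oxygens is silylated. On heating, 12 should open by conrotatory 4π electrocyclic cleavage of the C1–C4 bond, the C4 siloxy donor rotating outward (torquoselectivity) so that the alkenyl group turns inward and lies next to the ketene carbon of 13. Disrotatory 6π electrocyclisation then forms the C1–Cβ bond (quinone C4–C5), closes the only ring of the target as a six-membered carbocycle, and 14 tautomerises to the phenol 15; this is the thermal ring expansion of 4-alkenylcyclobutenones to hydroquinones known from squarate chemistry. No lasting stereocentre is made: the racemic C4 centre and the Cα=Cβ geometry are consumed, and the five E-alkenes of the chain see only neutral toluene at 110 °C. The regiochemistry is topological: the methoxy carbon C2 lies diagonally opposite C4 in the four-membered ring and must end para to the methyl-bearing Cα, so the future free OH (on C3) sits next to the carbonyl that flanks the methyl group, as the target demands. The step needs ring closure to outrun ketene capture (dimerisation, [2+2] with the Δ2′ alkene, adventitious water), which the cis-dienylketene geometry, the vinylic H on the inner face of Cβ, high dilution and the aprotic medium should secure.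

Step 6
Reactants: 15 bis(silyl) phenol
Product: 17 3-demethylubiquinone-6 (2-hydroxy-3-methoxy-6-methyl-5-[(all-E)-hexaprenyl]-1,4-benzoquinone), via benzenetriol 16 (not isolated)
Conditions: TBAF (2.2 equiv), AcOH (2.2 equiv), THF, 0 °C, Ar; then PhI(OAc)2 (1.05 equiv), 0 °C; citrate buffer work-up, dark
Reagents that add atoms: none
Why: Buffered fluoride cleaves the two aryl silyl ethers and the electron-rich benzenetriol is oxidised at once by the iodine(III) reagent (hydroquinone-to-quinone oxidation) to the 2-hydroxy-1,4-quinone, its most stable tautomer, under near-neutral, metal-free conditions that should leave the six alkenes and the methoxy group untouched.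

**Compound list**

1 | (2E,6E,10E,14E,18E)-3,7,11,15,19,23-hexamethyltetracosa-2,6,10,14,18,22-hexaen-1-ol (all-E-hexaprenol) | OC/C=C(\C)CC/C=C(\C)CC/C=C(\C)CC/C=C(\C)CC/C=C(\C)CCC=C(C)C | starting material
2 | all-E-hexaprenyl bromide | BrC/C=C(\C)CC/C=C(\C)CC/C=C(\C)CC/C=C(\C)CC/C=C(\C)CCC=C(C)C | intermediate
3 | 1-propynylmagnesium bromide | CC#C[Mg]Br | starting material
4 | (5E,9E,13E,17E,21E)-6,10,14,18,22,26-hexamethylheptacosa-5,9,13,17,21,25-hexaen-2-yne | CC#CC/C=C(\C)CC/C=C(\C)CC/C=C(\C)CC/C=C(\C)CC/C=C(\C)CCC=C(C)C | intermediate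
5 | chlorobis(cyclopentadienyl)[(2E)-heptaen-2-yl]zirconium (Zr on C2, cis to the C3–H) | C/C([Zr+2]Cl)=C\C/C=C(\C)CC/C=C(\C)CC/C=C(\C)CC/C=C(\C)CC/C=C(\C)CCC=C(C)C.[cH-]1cccc1.[cH-]1cccc1 | intermediate
6 | (2E,5E,9E,13E,17E,21E)-2-iodo-6,10,14,18,22,26-hexamethylheptacosa-2,5,9,13,17,21,25-heptaene | C/C(I)=C\C/C=C(\C)CC/C=C(\C)CC/C=C(\C)CC/C=C(\C)CC/C=C(\C)CCC=C(C)C | intermediate
7 | dimethyl squarate (3,4-dimethoxycyclobut-3-ene-1,2-dione) | COC1=C(OC)C(=O)C1=O | starting material
8 | 2-lithio analogue of 6 (Li cis to the vinylic H) | C/C([Li])=C\C/C=C(\C)CC/C=C(\C)CC/C=C(\C)CC/C=C(\C)CC/C=C(\C)CCC=C(C)C | intermediate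
9 | (±)-lithium alkoxide of the 4-alkenyl-4-hydroxy-2,3-dimethoxycyclobutenone | COC1=C(OC)C([O-])(/C(C)=C/C/C=C(\C)CC/C=C(\C)CC/C=C(\C)CC/C=C(\C)CC/C=C(\C)CCC=C(C)C)C1=O.[Li+] | intermediate
10 | (±)-4-(TBSO)-2,3-dimethoxy-4-[(2E,all-E)-heptaen-2-yl]cyclobut-2-en-1-one | COC1=C(OC)C(O[Si](C)(C)C(C)(C)C)(/C(C)=C/C/C=C(\C)CC/C=C(\C)CC/C=C(\C)CC/C=C(\C)CC/C=C(\C)CCC=C(C)C)C1=O | intermediate
11 | potassium 4-(TBSO)-2-methoxy-4-alkenyl-3-oxocyclobut-1-en-1-olate (mirror-symmetric anion) | COC1=C([O-])C(O[Si](C)(C)C(C)(C)C)(/C(C)=C/C/C=C(\C)CC/C=C(\C)CC/C=C(\C)CC/C=C(\C)CC/C=C(\C)CCC=C(C)C)C1=O.[K+] | intermediate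
12 | (±)-3,4-bis(TBSO)-2-methoxy-4-[(2E,all-E)-heptaen-2-yl]cyclobut-2-en-1-one | COC1=C(O[Si](C)(C)C(C)(C)C)C(O[Si](C)(C)C(C)(C)C)(/C(C)=C/C/C=C(\C)CC/C=C(\C)CC/C=C(\C)CC/C=C(\C)CC/C=C(\C)CCC=C(C)C)C1=O | intermediate
13 | dienylketene O=C=C(OMe)–C(OTBS)=C(OTBS)–C(CH3)=CH–hexaprenyl (ketene arm and alkenyl arm cis on the central C=C) | O=C=C(OC)/C(O[Si](C)(C)C(C)(C)C)=C(O[Si](C)(C)C(C)(C)C)\C(C)=C\C/C=C(\C)CC/C=C(\C)CC/C=C(\C)CC/C=C(\C)CC/C=C(\C)CCC=C(C)C | intermediate
14 | (±)-3,4-bis(TBSO)-2-methoxy-5-methyl-6-(all-E-hexaprenyl)cyclohexa-2,4-dien-1-one | O=C1C(OC)=C(O[Si](C)(C)C(C)(C)C)C(O[Si](C)(C)C(C)(C)C)=C(C)C1C/C=C(\C)CC/C=C(\C)CC/C=C(\C)CC/C=C(\C)CC/C=C(\C)CCC=C(C)C | intermediate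
15 | 3,4-bis(TBSO)-2-methoxy-5-methyl-6-(all-E-hexaprenyl)phenol | COc1c(O[Si](C)(C)C(C)(C)C)c(O[Si](C)(C)C(C)(C)C)c(C)c(C/C=C(\C)CC/C=C(\C)CC/C=C(\C)CC/C=C(\C)CC/C=C(\C)CCC=C(C)C)c1O | intermediate
16 | 5-(all-E-hexaprenyl)-3-methoxy-6-methylbenzene-1,2,4-triol (3-demethylubiquinol-6) | COc1c(O)c(O)c(C)c(C/C=C(\C)CC/C=C(\C)CC/C=C(\C)CC/C=C(\C)CC/C=C(\C)CCC=C(C)C)c1O | intermediate
17 | 3-demethylubiquinone-6 | COC1=C(O)C(=O)C(C)=C(C/C=C(\C)CC/C=C(\C)CC/C=C(\C)CC/C=C(\C)CC/C=C(\C)CCC=C(C)C)C1=O | target

**Step count and risks**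

Total steps: 6. Longest linear sequence: 6 (1 → 17).

**Step 5 (key step).**
- What may go wrong: the silanolate could attack the ring ketone and cleave the strained ring, or strip the C4 silyl ether. The labile enol silyl group could also be lost before the ring opens, so that the ketene is diverted.
- Fallback (from 10, back at 17): ring construction and oxygen differentiation would be separated.
- 10 would be heated as such (toluene, 110 °C), the parent case of this ring expansion. It should pass through the dimethoxy dienylketene F1 and the dimethoxy cyclohexadienone F2 to the mono-silylated ubiquinol-6 F3. In F3 the two hydroquinone oxygens are distinguished: free OH beside the chain, OTBS beside the methyl group.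
- Acetylation (Ac2O, pyridine) would give the aryl acetate F4, and fluoride (TBAF/AcOH) the 4-acetoxyphenol F5. The free OH of F5 now stands ortho to exactly the methoxy group that has to go.
- IBX (DMF, rt; oxidative demethylation of a 2-methoxyphenol) would give the acetoxy-ortho-quinone F6.
- Methanolysis of its vinylogous anhydride (K2CO3, MeOH, 0 °C, then citric acid) would free the 4-hydroxy-1,2-quinone, which is the tautomer of 17.

**Step 3.**
- What may go wrong: regiochemical equilibration of the hydrozirconation could be incomplete. Part of the metal would then sit on the carbon next to the CH2 group, and that error would end as the OH/OMe regioisomer of the target.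
- Fallback (from 2, back at 14 and hence 15): the position of the metal would be fixed by construction.
- Pd-catalysed distannylation of propyne with hexamethylditin would give (Z)-1,2-bis(trimethylstannyl)propene F7.
- A Stille coupling with 2 (Pd2(dba)3, AsPh3, THF) should engage only the unhindered terminal C–Sn bond and give the (Z)-alkenylstannane F8.
- Sn/Li exchange (MeLi, THF, −78 °C) would give the alkenyllithium F9. Addition to 7 would give the lithium alkoxide F10, and TBSOTf would give the (Z)-alkenyl isomer of 10 F11.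
- Under the conditions of step 5 this should run through the enolate F12, the bis(silyl ether) F13 and the dienylketene F14, now with the CH2 group on the inner face of Cβ. Ring closure erases the alkene geometry, so the sequence converges on 14.

**Step 6.**
- What may go wrong: the free triol could autoxidise in an uncontrolled way. Base could also induce cyclisation of the quinone onto the Δ2′ alkene (chromenol formation) during the fluoride treatment.
- Fallback (from 15, back at 17): the triol would never be set free.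
- Oxidative dearomatisation of the 4-silyloxyphenol 15 with PhI(OAc)2 in MeCN/THF/H2O at 0 °C would give the silyloxyquinone F15 directly.
- Its silyl vinylogous ester would then be hydrolysed with AcOH/THF/H2O at rt.

**Further compounds**

F1 | step 5 | dienylketene O=C=C(OMe)–C(OMe)=C(OTBS)–C(CH3)=CH–hexaprenyl | O=C=C(OC)/C(OC)=C(O[Si](C)(C)C(C)(C)C)\C(C)=C\C/C=C(\C)CC/C=C(\C)CC/C=C(\C)CC/C=C(\C)CC/C=C(\C)CCC=C(C)C
F2 | step 5 | (±)-4-(TBSO)-2,3-dimethoxy-5-methyl-6-(all-E-hexaprenyl)cyclohexa-2,4-dien-1-one | O=C1C(OC)=C(OC)C(O[Si](C)(C)C(C)(C)C)=C(C)C1C/C=C(\C)CC/C=C(\C)CC/C=C(\C)CC/C=C(\C)CC/C=C(\C)CCC=C(C)C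
F3 | step 5 | 4-(TBSO)-2,3-dimethoxy-5-methyl-6-(all-E-hexaprenyl)phenol | COc1c(OC)c(O[Si](C)(C)C(C)(C)C)c(C)c(C/C=C(\C)CC/C=C(\C)CC/C=C(\C)CC/C=C(\C)CC/C=C(\C)CCC=C(C)C)c1O
F4 | step 5 | 4-(TBSO)-2,3-dimethoxy-5-methyl-6-(all-E-hexaprenyl)phenyl acetate | COc1c(OC)c(O[Si](C)(C)C(C)(C)C)c(C)c(C/C=C(\C)CC/C=C(\C)CC/C=C(\C)CC/C=C(\C)CC/C=C(\C)CCC=C(C)C)c1OC(C)=O
F5 | step 5 | 4-acetoxy-2,3-dimethoxy-6-methyl-5-(all-E-hexaprenyl)phenol | COc1c(OC)c(O)c(C)c(C/C=C(\C)CC/C=C(\C)CC/C=C(\C)CC/C=C(\C)CC/C=C(\C)CCC=C(C)C)c1OC(C)=O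
F6 | step 5 | 4-acetoxy-3-methoxy-6-methyl-5-(all-E-hexaprenyl)cyclohexa-3,5-diene-1,2-dione | COC1=C(OC(C)=O)C(C/C=C(\C)CC/C=C(\C)CC/C=C(\C)CC/C=C(\C)CC/C=C(\C)CCC=C(C)C)=C(C)C(=O)C1=O
F7 | step 3 | (Z)-1,2-bis(trimethylstannyl)prop-1-ene | C/C([Sn](C)(C)C)=C/[Sn](C)(C)C
F8 | step 3 | (2Z,5E,9E,13E,17E,21E)-2-(trimethylstannyl)-6,10,14,18,22,26-hexamethylheptacosa-2,5,9,13,17,21,25-heptaene | C/C([Sn](C)(C)C)=C/C/C=C(\C)CC/C=C(\C)CC/C=C(\C)CC/C=C(\C)CC/C=C(\C)CCC=C(C)C
F9 | step 3 | 2-lithio analogue of F8 (Li cis to the CH2 group) | C/C([Li])=C/C/C=C(\C)CC/C=C(\C)CC/C=C(\C)CC/C=C(\C)CC/C=C(\C)CCC=C(C)C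
F10 | step 3 | (±)-lithium alkoxide, (2Z)-alkenyl isomer of 9 | COC1=C(OC)C([O-])(/C(C)=C\C/C=C(\C)CC/C=C(\C)CC/C=C(\C)CC/C=C(\C)CC/C=C(\C)CCC=C(C)C)C1=O.[Li+]
F11 | step 3 | (±)-(2Z)-alkenyl isomer of 10 | COC1=C(OC)C(O[Si](C)(C)C(C)(C)C)(/C(C)=C\C/C=C(\C)CC/C=C(\C)CC/C=C(\C)CC/C=C(\C)CC/C=C(\C)CCC=C(C)C)C1=O
F12 | step 3 | potassium enolate, (2Z)-alkenyl isomer of 11 | COC1=C([O-])C(O[Si](C)(C)C(C)(C)C)(/C(C)=C\C/C=C(\C)CC/C=C(\C)CC/C=C(\C)CC/C=C(\C)CC/C=C(\C)CCC=C(C)C)C1=O.[K+]
F13 | step 3 | (±)-bis(silyl ether), (2Z)-alkenyl isomer of 12 | COC1=C(O[Si](C)(C)C(C)(C)C)C(O[Si](C)(C)C(C)(C)C)(/C(C)=C\C/C=C(\C)CC/C=C(\C)CC/C=C(\C)CC/C=C(\C)CC/C=C(\C)CCC=C(C)C)C1=O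
F14 | step 3 | dienylketene, Cα=Cβ geometric isomer of 13 | O=C=C(OC)/C(O[Si](C)(C)C(C)(C)C)=C(O[Si](C)(C)C(C)(C)C)\C(C)=C/C/C=C(\C)CC/C=C(\C)CC/C=C(\C)CC/C=C(\C)CC/C=C(\C)CCC=C(C)C
F15 | step 6 | 2-(TBSO)-3-methoxy-6-methyl-5-(all-E-hexaprenyl)-1,4-benzoquinone | COC1=C(O[Si](C)(C)C(C)(C)C)C(=O)C(C)=C(C/C=C(\C)CC/C=C(\C)CC/C=C(\C)CC/C=C(\C)CC/C=C(\C)CCC=C(C)C)C1=O
A1 | direct plan | 3,4,5-trimethoxytoluene | COc1cc(C)cc(OC)c1OC
A2 | direct plan | 2-(benzyloxy)-3-methoxy-6-methyl-1,4-benzoquinone | COC1=C(OCc2ccccc2)C(=O)C(C)=CC1=O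
A3 | direct plan | 2-(benzyloxy)-3-methoxy-6-methylbenzene-1,4-diol | COc1c(OCc2ccccc2)c(O)c(C)cc1O
A4 | direct plan | all-E-hexaprenol | OC/C=C(\C)CC/C=C(\C)CC/C=C(\C)CC/C=C(\C)CC/C=C(\C)CCC=C(C)C
A5 | direct plan | 2-(benzyloxy)-3-methoxy-6-methyl-5-(all-E-hexaprenyl)-1,4-benzoquinone | COC1=C(OCc2ccccc2)C(=O)C(C)=C(C/C=C(\C)CC/C=C(\C)CC/C=C(\C)CC/C=C(\C)CC/C=C(\C)CCC=C(C)C)C1=O
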